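Read the end first.

the same everywhere: substrate 2.3 M (fed, over 3.0 min)
- north-east: solid reagent 0.69 M; run made earlier; the fed solution adds 0.50 times the starting volume
- flask: solid reagent 1.38 M; the fed solution adds 0.50 times the starting volume; time 20 h

north-east run (percent of the substrate charged)

| time / h | substrate / % | isomer of the product A / % | target / % |
|---|---|---|---|
| 0.833 | 85.5 | 10.0 | 1.0 |
| 1.50 | 75.2 | 19.6 | 2.1 |
| 2.50 | 72.8 | 23.6 | 0 |
| 3.00 | 72.3 | 22.0 | 0.9 |
| 4.00 | 72.2 | 23.2 | 0 |

(standard deviation of a reading: 1 percentage point)

- charges are per starting volume, the dose included; the dosed solution carries all of it
- given per volume of solution although it is solid: solid reagent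
- the earlier runs were read with a standard deviation of 1 percentage point
- steps under discussion: substrate + partner <-> target; substrate + partner <-> isomer of the product A; solid reagent <-> partner; target <-> isomer of the product B
- at the start none of the solid reagent is in solution
- the reaction counts as stopped when no species that holds the substrate changes by six tenths of a point or more over the second half of the time

* which holds at 20 h: what has brought the reaction to rest, or that it has not come to rest (for what has run out or reacted, a solid counts together with what of it has only dissolved) (it is still moving / the partner has run out first / forward and back rates have come level / all of the substrate has reacted)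
* conversion of substrate at 20 h
* amount of isomer of the product A at 20 h, in percent of the substrate charged

In the north-east run substrate stays within scatter from 2.50 h on, ending at 72.2 %, so 27.8 % has reacted. The solid reagent, the limiting reagent there, allows 30.0 %. Take the gap of 2.2 percentage points as dissolved partner left over, 0.0337 M after the feed's dilution. That gives 11.4 /M: call it the rest constant, reacted over unreacted substrate per unit of dissolved partner at rest. Hold it loosely, since a gap of that size stands against a scatter of 1 point.

Now turn the settings. Leave the feed: 3.0 min is far shorter than the 2.50 h after which the north-east run stands still. Double the solid, and the cap rises to 60.0 %. At the early north-east pace, an estimate, that cap lies about 3.45 h away, shorter than 20 h, so time should not matter. Set reacted over unreacted equal to 17.5 times the cap less the conversion, and take the smaller root of that quadratic. My reckoning gives 53.4 %. With the north-east share of isomer of the product A, 83.5 %, that makes 44.6 %.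

The forecast says forward and back rates have come level, with a conversion of 53 % and 44 % of isomer of the product A: “with partner still left, so the end is an equilibrium, reached well before 20 h”. Its 44 % stands against my 44.6 %.

In the flask forward and back rates have come level, with a conversion of 57.7 % and 48.2 % of isomer of the product A.

    substrate + partner ⇌ target (K = 0.311 /M, k = 0.00439 /M/s)
    substrate + partner ⇌ isomer of the product A (K = 33.0 /M, k = 0.00152 /M/s)
    solid reagent ⇌ partner, rate k3*(cs3 - [partner]) while solid is left; crystals form when [partner] > cs3 (solubility = 0.120 M, k = 9.13 × 10⁻⁴ /s)
    target ⇌ isomer of the product B (K = 20.0, k = 0.00174 /s)

The conversion in this flask ends 4.3 points above my reckoning, with partner at 0.0346 M and solid reagent at 0 % of its charge. Neither the gradual feed nor the pace of dissolving moves its conversion. Carry the rest constant to the neighbour flask with 0.83 M of solid reagent: the cap is 36.1 %, and the same root gives 33.2 %. That neighbour flask gives a conversion of 35.2 %, with partner at 0.0137 M and 29.4 % of isomer of the product A.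

(The earlier runs and the new flask are simulated with made-up constants; the scatter is artificial.)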